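**Retrosynthetic overview**

1. The target is reached from saturated bicyclic keto acetate 28 by dehydrogenation to the C11=C12 enone and removal of the C10 silyl ether.
2. Key disconnection: the C8–C15 bond of ring D (cyclopentane C8–C14–C13–C16–C15 of the bicyclo[3.2.1]octane), made by a reductive, polarity-reversed aldol of enal 25. It is possible because C8 is the α-carbon of the C9 ketone and C15 carries its oxygen β to that ketone (β-acyloxy ketone retron), and because C8 and C13 are 1,3-related on ring C, so the C13 arm can only bridge cis and C13 alone dictates C8.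
3. C6–C7 bond: Barton decarboxylative addition of lactone acid 10 to α-methylene ketone 21 on the convex lactone face; the same step places the reductively cleavable pyridylthio group on C8.
4. Acid 10 comes from a 3-oxocyclohexenecarboxylate by copper-catalyzed asymmetric conjugate methylation/glyoxylate aldol (C4), lactonization, methylenation and Mukaiyama hydration (C10). Enone 21 comes from a 4-substituted cyclohexanone desymmetrized by a chiral lithium amide (C13).
5. Ring order: rings A and C are bought as cyclohexanes; the lactone ring is closed in step 3; ring D is closed last, in step 18.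

Key step: step 18

Remark on the chemistry: locants are those of the ent-kaurane skeleton (ring A = C1–C5, C10; C18 and C20 methyls; lactone C19(=O)–O–C6; C7 methylene; ring C = C8, C9, C11–C14; bridge C15–C16; C17 exocyclic methylene).
Remark on the chemistry: compounds 4–10 are carried as C6 epimers because C6 becomes a radical in step 15; the minor enantiomer of 21 ends as a diastereomer of 23 and is removed there.

**Step 1**
Reactants: 1 3-oxocyclohex-1-ene-1-carboxylic acid
Product: 2 tert-butyl 3-oxocyclohex-1-ene-1-carboxylate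
Conditions: Boc2O, DMAP (cat.), t-BuOH, rt
Reagents that add atoms: di-tert-butyl dicarbonate, CC(C)(C)OC(=O)OC(=O)OC(C)(C)C
Why: DMAP-catalyzed esterification through the mixed carbonic anhydride gives the bulky ester wanted for the conjugate addition and for the later acidolysis, and no stereocenter is formed.

**Step 2**
Reactants: 2 tert-butyl 3-oxocyclohex-1-ene-1-carboxylate
Product: 4 tert-butyl (1R)-2-(2-ethoxy-1-hydroxy-2-oxoethyl)-1-methyl-3-oxocyclohexane-1-carboxylate, via methylzinc enolate 3 (not isolated)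
Conditions: Me2Zn, Cu(OTf)2 (cat.), chiral sulfonate-bearing N-heterocyclic carbene ligand (cat., from its imidazolinium salt), Et2O, −30 °C; then ethyl glyoxylate, −78 °C; aq. NH4Cl
Reagents that add atoms: dimethylzinc, C[Zn]C; ethyl glyoxylate, CCOC(=O)C=O
Why: Copper-catalyzed asymmetric conjugate addition of methyl to the β-carbon C4 sets the quaternary centre (ligand antipode chosen for 4R) and the zinc enolate formed regiospecifically at C5 is trapped in a tandem aldol reaction, the new centres at C5 and C6 arising as mixtures that converge later.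

**Step 3**
Reactants: 4 tert-butyl (1R)-2-(2-ethoxy-1-hydroxy-2-oxoethyl)-1-methyl-3-oxocyclohexane-1-carboxylate
Product: 6 ethyl (3aS,7aR)-7a-methyl-1,4-dioxo-octahydro-2-benzofuran-3-carboxylate, via hydroxy keto acid 5 (not isolated)
Conditions: CF3CO2H, CH2Cl2, 0 °C to rt; then toluene, 60 °C
Reagents that add atoms: none
Why: Acidolysis of the tert-butyl ester is followed by γ-lactonization of the C19 acid onto the C6 hydroxyl, and because C5 equilibrates through the enol (or through reversible dehydration and oxa-Michael addition) the material should funnel into the cis-fused lactone (5S), the preferred fusion of this angularly methylated bicycle.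

**Step 4**
Reactants: 6 ethyl (3aS,7aR)-7a-methyl-1,4-dioxo-octahydro-2-benzofuran-3-carboxylate
Product: 7 ethyl (3aS,7aR)-7a-methyl-4-methylidene-1-oxo-octahydro-2-benzofuran-3-carboxylate
Conditions: Zn, CH2Br2, TiCl4, THF/CH2Cl2, 0 °C to rt
Reagents that add atoms: dibromomethane, BrCBr
Why: The non-basic Takai–Lombardo methylenation converts the hindered C10 ketone into the exocyclic alkene without E1cB opening of the β-acyloxy ketone and leaves ester and lactone untouched, no stereocenter being formed.

**Step 5**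
Reactants: 7 ethyl (3aS,7aR)-7a-methyl-4-methylidene-1-oxo-octahydro-2-benzofuran-3-carboxylate
Product: 8 ethyl (3aS,4R,7aR)-4-hydroxy-4,7a-dimethyl-1-oxo-octahydro-2-benzofuran-3-carboxylate
Conditions: Co(acac)2 (cat.), PhSiH3, O2 (1 atm), THF, rt
Reagents that add atoms: dioxygen, O=O
Why: Mukaiyama (hydrogen-atom-transfer) Markovnikov hydration generates the tertiary C10 radical, which should capture O2 on the convex face of the cis-fused bicycle, anti to the lactone ring and equatorial on ring A, so that the hydroxyl ends trans to C6 and the new C20 methyl cis to it (10R).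

**Step 6**
Reactants: 8 ethyl (3aS,4R,7aR)-4-hydroxy-4,7a-dimethyl-1-oxo-octahydro-2-benzofuran-3-carboxylate
Product: 9 ethyl (3aS,4R,7aR)-4,7a-dimethyl-1-oxo-4-(triethylsilyloxy)-octahydro-2-benzofuran-3-carboxylate
Conditions: Et3SiOTf, 2,6-lutidine, CH2Cl2, −40 to 0 °C
Reagents that add atoms: triethylsilyl trifluoromethanesulfonate, CC[Si](CC)(CC)OS(=O)(=O)C(F)(F)F
Why: Silylation with a silyl triflate and a hindered base masks the tertiary alcohol so that it cannot protonate the samarium enolate of step 18, and no stereocenter is touched.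

**Step 7**
Reactants: 9 ethyl (3aS,4R,7aR)-4,7a-dimethyl-1-oxo-4-(triethylsilyloxy)-octahydro-2-benzofuran-3-carboxylate
Product: 10 (3aS,4R,7aR)-4,7a-dimethyl-1-oxo-4-(triethylsilyloxy)-octahydro-2-benzofuran-3-carboxylic acid
Conditions: LiOH, THF/H2O, 0 °C; then 1 M HCl to pH 3
Reagents that add atoms: lithium hydroxide, [Li+].[OH-]
Why: Saponification of the activated α-acyloxy ethyl ester gives the α-oxy acid needed for decarboxylation, any opened lactone reclosing on acidification, and the C6 configuration is irrelevant because this centre becomes a radical in step 15.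

**Step 8**
Reactants: 11 ethyl 2-(1,4-dioxaspiro[4.5]decan-8-yl)acetate
Product: 12 2-(1,4-dioxaspiro[4.5]decan-8-yl)acetaldehyde
Conditions: i-Bu2AlH, toluene, −78 °C; aq. potassium sodium tartrate
Reagents that add atoms: none
Why: Partial reduction of the ester through the stable tetrahedral aluminium hemiacetal (DIBAL-H reduction) gives the aldehyde, and no stereocenter is formed.

**Step 9**
Reactants: 12 2-(1,4-dioxaspiro[4.5]decan-8-yl)acetaldehyde
Product: 13 2-(1,4-dioxaspiro[4.5]decan-8-yl)prop-2-enal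
Conditions: aq. CH2O (37%), pyrrolidine (cat.), propanoic acid (cat.), i-PrOH, 45 °C
Reagents that add atoms: formaldehyde, C=O
Why: Amine-catalyzed Mannich condensation and elimination (organocatalytic α-methylenation of an aldehyde) installs C17 and gives the 2-substituted acrolein, no stereocenter being formed.

**Step 10**
Reactants: 13 2-(1,4-dioxaspiro[4.5]decan-8-yl)prop-2-enal
Product: 14 2-(1,4-dioxaspiro[4.5]decan-8-yl)prop-2-en-1-ol
Conditions: NaBH4, CeCl3·7H2O, MeOH, −20 °C
Reagents that add atoms: none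
Why: Luche 1,2-reduction converts the enal into the allylic alcohol, a form of C15 that is inert to the bases and radicals used before the key step.

**Step 11**
Reactants: 14 2-(1,4-dioxaspiro[4.5]decan-8-yl)prop-2-en-1-ol
Product: 15 tert-butyl{[2-(1,4-dioxaspiro[4.5]decan-8-yl)prop-2-en-1-yl]oxy}dimethylsilane
Conditions: t-BuMe2SiCl, imidazole, CH2Cl2, rt
Reagents that add atoms: tert-butyldimethylsilyl chloride, CC(C)(C)[Si](C)(C)Cl
Why: Standard imidazole-promoted silylation protects the primary allylic alcohol as a TBS ether that survives the ketal hydrolysis and the strong base of step 13.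

**Step 12**
Reactants: 15 tert-butyl{[2-(1,4-dioxaspiro[4.5]decan-8-yl)prop-2-en-1-yl]oxy}dimethylsilane
Product: 16 4-{3-[(tert-butyldimethylsilyl)oxy]prop-1-en-2-yl}cyclohexan-1-one
Conditions: PPTS (cat.), acetone/H2O, 50 °C
Reagents that add atoms: water, O
Why: Mild acid-catalyzed ketal hydrolysis releases the prochiral 4-substituted cyclohexanone while the primary TBS ether should survive.

**Step 13**
Reactants: 16 4-{3-[(tert-butyldimethylsilyl)oxy]prop-1-en-2-yl}cyclohexan-1-one
Product: 18 tert-butyldimethyl({2-[(1R)-4-(trimethylsilyloxy)cyclohex-3-en-1-yl]prop-2-en-1-yl}oxy)silane, via lithium enolate 17 (not isolated)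
Conditions: lithium (S,S)-bis(1-phenylethyl)amide, Me3SiCl (in situ quench), THF, −100 °C
Reagents that add atoms: chlorotrimethylsilane, C[Si](C)(C)Cl
Why: Enantioselective deprotonation of a prochiral 4-substituted cyclohexanone by a chiral lithium amide with internal silyl quench differentiates the enantiotopic α-methylene groups and thereby defines C13 as R (the sense of the (S,S)-amide is assigned by analogy with 4-alkylcyclohexanones and the antipode is taken if it proves opposite).

**Step 14**
Reactants: 18 tert-butyldimethyl({2-[(1R)-4-(trimethylsilyloxy)cyclohex-3-en-1-yl]prop-2-en-1-yl}oxy)silane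
Product: 21 (4R)-4-{3-[(tert-butyldimethylsilyl)oxy]prop-1-en-2-yl}-2-methylidenecyclohexan-1-one, via Mannich base 19 (not isolated), via ammonium iodide 20 (not isolated)
Conditions: CH2=NMe2+ I−, CH2Cl2, rt; then MeI; then aq. NaHCO3; used at once
Reagents that add atoms: N,N-dimethylmethyleneiminium iodide, C=[N+](C)C.[I-]
Why: Regiospecific Mannich reaction of the enol silane at C8 followed by quaternization and E1cB elimination (α-methylenation of a ketone) installs C7 as an exocyclic methylene on the α-carbon selected in step 13, so the C13 configuration is carried through unchanged.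

**Step 15**
Reactants: 10 (3aS,4R,7aR)-4,7a-dimethyl-1-oxo-4-(triethylsilyloxy)-octahydro-2-benzofuran-3-carboxylic acid; 21 (4R)-4-{3-[(tert-butyldimethylsilyl)oxy]prop-1-en-2-yl}-2-methylidenecyclohexan-1-one
Product: 23 (4R)-2-{[(1R,3aR,7R,7aS)-3a,7-dimethyl-3-oxo-7-(triethylsilyloxy)octahydro-2-benzofuran-1-yl]methyl}-4-{3-[(tert-butyldimethylsilyl)oxy]prop-1-en-2-yl}-2-(pyridin-2-ylsulfanyl)cyclohexan-1-one, via Barton ester 22 (not isolated)
Conditions: 10, 1-hydroxypyridine-2(1H)-thione, DCC, CH2Cl2, 0 °C, dark; then 21 (2 equiv), tungsten lamp, 0 °C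
Reagents that add atoms: 1-hydroxypyridine-2(1H)-thione, On1ccccc1=S
Why: In this Barton decarboxylative radical addition the α-acyloxy C6 radical should add to the unsubstituted methylene terminus of the enone on the convex face of the cis-fused lactone (C7 exo and cis to H5, 6R), and the tertiary α-keto radical propagates the chain by abstracting the pyridylthio group, which puts on C8 the reductively cleavable substituent that step 18 needs (C8 epimers are inconsequential).

**Step 16**
Reactants: 23 C8-pyridylthio ketone with TBS ether at C15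
Product: 24 (4R)-2-{[(1R,3aR,7R,7aS)-3a,7-dimethyl-3-oxo-7-(triethylsilyloxy)octahydro-2-benzofuran-1-yl]methyl}-4-(3-hydroxyprop-1-en-2-yl)-2-(pyridin-2-ylsulfanyl)cyclohexan-1-one
Conditions: camphorsulfonic acid (cat.), MeOH/CH2Cl2, 0 °C
Reagents that add atoms: none
Why: Acid-catalyzed methanolysis is sterically controlled and should remove the unhindered primary allylic TBS ether much faster than the tertiary TES ether.

**Step 17**
Reactants: 24 C8-pyridylthio ketone with free allylic alcohol at C15
Product: 25 2-[(1R)-3-{[(1R,3aR,7R,7aS)-3a,7-dimethyl-3-oxo-7-(triethylsilyloxy)octahydro-2-benzofuran-1-yl]methyl}-4-oxo-3-(pyridin-2-ylsulfanyl)cyclohexyl]prop-2-enal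
Conditions: MnO2, CH2Cl2, rt
Reagents that add atoms: none
Why: Chemoselective allylic oxidation with MnO2 gives the enal without touching the sulfide, the ketone or the silyl ether.

**Step 18**
Reactants: 25 enal bearing the C8-pyridylthio ketone
Product: 28 (1R,5R,7R)-1-{[(1R,3aR,7R,7aS)-3a,7-dimethyl-3-oxo-7-(triethylsilyloxy)octahydro-2-benzofuran-1-yl]methyl}-6-methylidene-2-oxobicyclo[3.2.1]octan-7-yl acetate, via samarium enolate 26 (not isolated), via samarium aldolate 27 (not isolated)
Conditions: SmI2 (2.3 equiv, added to the substrate), THF, −78 °C; then Ac2O, DMAP (cat.), −78 to 0 °C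
Reagents that add atoms: acetic anhydride, CC(=O)OC(C)=O
Why: Proposed new method: two single-electron transfers from divalent samarium to the α-(pyridin-2-ylthio) ketone expel the thiolate and give the trivalent samarium enolate regiospecifically at C8, which adds to the C15 aldehyde and is acetylated in the flask; the closest known reaction types are the samarium Reformatsky-type aldol cyclization of α-halo ketones and the SmI2 cleavage of α-arylthio ketones to enolates. Ring D (C8–C14–C13–C16–C15) is closed in the 5-(enolexo)-exo-trig mode, which joins two carbons that are both electrophilic in the precursor. C8 is controlled by C13, because the C13 arm can bond to C8 only cis across ring C (8R), and C15 is controlled by the closed Zimmerman–Traxler-type transition state in which trivalent samarium bridges the enolate oxygen on C9 and the aldehyde oxygen, which places O15 syn to C9 and endo on the two-carbon bridge (15R). The step needs reduction of the C–S bond in preference to the enal and the ketone, which the much faster electron transfer to α-heterosubstituted ketones at −78 °C and the slow addition of SmI2 should secure, enolization at C8 and not at C11, which the position of the sulfur secures, and 1,2- instead of 1,4-attack on the enal, which is secured because attack at C17 would be a 5-endo-trig closure. Acetylation of the samarium aldolate at low temperature should suppress retro-aldol cleavage and gives the C15 acetate directly.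

**Step 19**
Reactants: 28 saturated bicyclic keto acetate (TES ether)
Product: 30 (1R,5S,7R)-1-{[(1R,3aR,7R,7aS)-3a,7-dimethyl-3-oxo-7-(triethylsilyloxy)octahydro-2-benzofuran-1-yl]methyl}-6-methylidene-2-oxobicyclo[3.2.1]oct-3-en-7-yl acetate, via silyl enol ether 29 (not isolated)
Conditions: Me3SiOTf, Et3N, CH2Cl2, 0 °C; then IBX·MPO (MPO = 4-methoxypyridine N-oxide), DMSO, rt
Reagents that add atoms: none
Why: Soft enolization can only go towards C11 because C8 is quaternary, and IBX-mediated dehydrogenation of the enol silane (a Saegusa-type oxidation without palladium, which spares the allylic acetate) gives the C11=C12 enone without touching a stereocenter.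

**Step 20**
Reactants: 30 TES ether of the target
Product: 31 CNP0172716.1
Conditions: HF·pyridine, THF, 0 °C to rt
Reagents that add atoms: none
Why: Fluoride-mediated desilylation of the tertiary TES ether liberates the C10 hydroxyl without affecting the acetate, the enone or the lactone.

**Compound list**

1 | 3-oxocyclohex-1-ene-1-carboxylic acid | O=C(O)C1=CC(=O)CCC1 | starting material
2 | tert-butyl 3-oxocyclohex-1-ene-1-carboxylate | CC(C)(C)OC(=O)C1=CC(=O)CCC1 | intermediate
3 | methylzinc enolate of tert-butyl (1R)-1-methyl-3-oxocyclohexane-1-carboxylate (enolate towards C2 of the ring) | CC(C)(C)OC(=O)[C@]1(C)CCCC(O[Zn]C)=C1 | intermediate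
4 | tert-butyl (1R)-2-(2-ethoxy-1-hydroxy-2-oxoethyl)-1-methyl-3-oxocyclohexane-1-carboxylate (epimers at ring C2 and at the carbinol carbon) | CC(C)(C)OC(=O)[C@]1(C)CCCC(=O)C1C(O)C(=O)OCC | intermediate
5 | (1R)-2-(2-ethoxy-1-hydroxy-2-oxoethyl)-1-methyl-3-oxocyclohexane-1-carboxylic acid | OC(=O)[C@]1(C)CCCC(=O)C1C(O)C(=O)OCC | intermediate
6 | ethyl (3aS,7aR)-7a-methyl-1,4-dioxo-octahydro-2-benzofuran-3-carboxylate (cis-fused; C3 epimers) | CCOC(=O)C1OC(=O)[C@]2(C)CCCC(=O)[C@H]12 | intermediate
7 | ethyl (3aS,7aR)-7a-methyl-4-methylidene-1-oxo-octahydro-2-benzofuran-3-carboxylate (C3 epimers) | CCOC(=O)C1OC(=O)[C@]2(C)CCCC(=C)[C@H]12 | intermediate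
8 | ethyl (3aS,4R,7aR)-4-hydroxy-4,7a-dimethyl-1-oxo-octahydro-2-benzofuran-3-carboxylate (C3 epimers) | CCOC(=O)C1OC(=O)[C@]2(C)CCC[C@@](C)(O)[C@H]12 | intermediate
9 | ethyl (3aS,4R,7aR)-4,7a-dimethyl-1-oxo-4-(triethylsilyloxy)-octahydro-2-benzofuran-3-carboxylate (C3 epimers) | CCOC(=O)C1OC(=O)[C@]2(C)CCC[C@@](C)(O[Si](CC)(CC)CC)[C@H]12 | intermediate
10 | (3aS,4R,7aR)-4,7a-dimethyl-1-oxo-4-(triethylsilyloxy)-octahydro-2-benzofuran-3-carboxylic acid (C3 epimers) | OC(=O)C1OC(=O)[C@]2(C)CCC[C@@](C)(O[Si](CC)(CC)CC)[C@H]12 | intermediate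
11 | ethyl 2-(1,4-dioxaspiro[4.5]decan-8-yl)acetate | CCOC(=O)CC1CCC2(CC1)OCCO2 | starting material
12 | 2-(1,4-dioxaspiro[4.5]decan-8-yl)acetaldehyde | O=CCC1CCC2(CC1)OCCO2 | intermediate
13 | 2-(1,4-dioxaspiro[4.5]decan-8-yl)prop-2-enal | C=C(C=O)C1CCC2(CC1)OCCO2 | intermediate
14 | 2-(1,4-dioxaspiro[4.5]decan-8-yl)prop-2-en-1-ol | C=C(CO)C1CCC2(CC1)OCCO2 | intermediate
15 | tert-butyl{[2-(1,4-dioxaspiro[4.5]decan-8-yl)prop-2-en-1-yl]oxy}dimethylsilane | C=C(CO[Si](C)(C)C(C)(C)C)C1CCC2(CC1)OCCO2 | intermediate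
16 | 4-{3-[(tert-butyldimethylsilyl)oxy]prop-1-en-2-yl}cyclohexan-1-one | C=C(CO[Si](C)(C)C(C)(C)C)C1CCC(=O)CC1 | intermediate
17 | lithium (4R)-4-{3-[(tert-butyldimethylsilyl)oxy]prop-1-en-2-yl}cyclohex-1-en-1-olate | C=C(CO[Si](C)(C)C(C)(C)C)[C@@H]1CCC(O[Li])=CC1 | intermediate
18 | tert-butyldimethyl({2-[(1R)-4-(trimethylsilyloxy)cyclohex-3-en-1-yl]prop-2-en-1-yl}oxy)silane | C=C(CO[Si](C)(C)C(C)(C)C)[C@@H]1CCC(O[Si](C)(C)C)=CC1 | intermediate
19 | (4R)-4-{3-[(tert-butyldimethylsilyl)oxy]prop-1-en-2-yl}-2-[(dimethylamino)methyl]cyclohexan-1-one (C2 epimers) | C=C(CO[Si](C)(C)C(C)(C)C)[C@@H]1CCC(=O)C(CN(C)C)C1 | intermediate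
20 | {[(5R)-5-{3-[(tert-butyldimethylsilyl)oxy]prop-1-en-2-yl}-2-oxocyclohexyl]methyl}trimethylammonium iodide | C=C(CO[Si](C)(C)C(C)(C)C)[C@@H]1CCC(=O)C(C[N+](C)(C)C)C1.[I-] | intermediate
21 | (4R)-4-{3-[(tert-butyldimethylsilyl)oxy]prop-1-en-2-yl}-2-methylidenecyclohexan-1-one | C=C(CO[Si](C)(C)C(C)(C)C)[C@@H]1CCC(=O)C(=C)C1 | intermediate
22 | 2-thioxopyridin-1(2H)-yl ester of acid 10 (Barton ester) | S=C3C=CC=CN3OC(=O)C1OC(=O)[C@]2(C)CCC[C@@](C)(O[Si](CC)(CC)CC)[C@H]12 | intermediate
23 | (4R)-2-{[(1R,3aR,7R,7aS)-3a,7-dimethyl-3-oxo-7-(triethylsilyloxy)octahydro-2-benzofuran-1-yl]methyl}-4-{3-[(tert-butyldimethylsilyl)oxy]prop-1-en-2-yl}-2-(pyridin-2-ylsulfanyl)cyclohexan-1-one (C2 epimers; 4R,5S,6R,10R,13R in skeleton locants) | C=C(CO[Si](C)(C)C(C)(C)C)[C@@H]1CCC(=O)C(C[C@H]2OC(=O)[C@]3(C)CCC[C@@](C)(O[Si](CC)(CC)CC)[C@H]23)(Sc2ccccn2)C1 | intermediate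
24 | (4R)-2-{[(1R,3aR,7R,7aS)-3a,7-dimethyl-3-oxo-7-(triethylsilyloxy)octahydro-2-benzofuran-1-yl]methyl}-4-(3-hydroxyprop-1-en-2-yl)-2-(pyridin-2-ylsulfanyl)cyclohexan-1-one (C2 epimers) | C=C(CO)[C@@H]1CCC(=O)C(C[C@H]2OC(=O)[C@]3(C)CCC[C@@](C)(O[Si](CC)(CC)CC)[C@H]23)(Sc2ccccn2)C1 | intermediate
25 | 2-[(1R)-3-{[(1R,3aR,7R,7aS)-3a,7-dimethyl-3-oxo-7-(triethylsilyloxy)octahydro-2-benzofuran-1-yl]methyl}-4-oxo-3-(pyridin-2-ylsulfanyl)cyclohexyl]prop-2-enal (epimers at the sulfur-bearing carbon) | C=C(C=O)[C@@H]1CCC(=O)C(C[C@H]2OC(=O)[C@]3(C)CCC[C@@](C)(O[Si](CC)(CC)CC)[C@H]23)(Sc2ccccn2)C1 | intermediate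
26 | diiodosamarium enolate of 25 after loss of the pyridylthio group (C8=C9–O–SmI2, 13R) | C=C(C=O)[C@@H]1CCC(O[Sm](I)I)=C(C[C@H]2OC(=O)[C@]3(C)CCC[C@@](C)(O[Si](CC)(CC)CC)[C@H]23)C1 | intermediate
27 | diiodosamarium C15 alkoxide of the bicyclo[3.2.1]octanone (aldolate; 8R,13R,15R) | C=C1[C@@H]2CCC(=O)[C@@](C[C@H]3OC(=O)[C@]4(C)CCC[C@@](C)(O[Si](CC)(CC)CC)[C@H]34)(C2)[C@@H]1O[Sm](I)I | intermediate
28 | (1R,5R,7R)-1-{[(1R,3aR,7R,7aS)-3a,7-dimethyl-3-oxo-7-(triethylsilyloxy)octahydro-2-benzofuran-1-yl]methyl}-6-methylidene-2-oxobicyclo[3.2.1]octan-7-yl acetate | C=C1[C@@H]2CCC(=O)[C@@](C[C@H]3OC(=O)[C@]4(C)CCC[C@@](C)(O[Si](CC)(CC)CC)[C@H]34)(C2)[C@@H]1OC(C)=O | intermediate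
29 | (1R,5R,7R)-1-{[(1R,3aR,7R,7aS)-3a,7-dimethyl-3-oxo-7-(triethylsilyloxy)octahydro-2-benzofuran-1-yl]methyl}-6-methylidene-2-(trimethylsilyloxy)bicyclo[3.2.1]oct-2-en-7-yl acetate | C=C1[C@@H]2CC=C(O[Si](C)(C)C)[C@@](C[C@H]3OC(=O)[C@]4(C)CCC[C@@](C)(O[Si](CC)(CC)CC)[C@H]34)(C2)[C@@H]1OC(C)=O | intermediate
30 | (1R,5S,7R)-1-{[(1R,3aR,7R,7aS)-3a,7-dimethyl-3-oxo-7-(triethylsilyloxy)octahydro-2-benzofuran-1-yl]methyl}-6-methylidene-2-oxobicyclo[3.2.1]oct-3-en-7-yl acetate | C=C1[C@@H]2C=CC(=O)[C@@](C[C@H]3OC(=O)[C@]4(C)CCC[C@@](C)(O[Si](CC)(CC)CC)[C@H]34)(C2)[C@@H]1OC(C)=O | intermediate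
31 | CNP0172716.1, (1R,5S,7R)-1-{[(1R,3aR,7R,7aS)-7-hydroxy-3a,7-dimethyl-3-oxo-octahydro-2-benzofuran-1-yl]methyl}-6-methylidene-2-oxobicyclo[3.2.1]oct-3-en-7-yl acetate | C=C1[C@@H]2C=CC(=O)[C@@](C[C@H]3OC(=O)[C@]4(C)CCC[C@@](C)(O)[C@H]34)(C2)[C@@H]1OC(C)=O | target

**Step count and risks**

Total step count: 20. Longest linear sequence: 13 steps (steps 8–14 followed by steps 15–20; the lactone branch, steps 1–7 followed by 15–20, is equally long).

The three steps most likely to fail:

1. Step 18 (proposed new method). Electron transfer to the enal (ketyl formation, pinacol coupling or conjugate reduction) may compete with C–S cleavage, or the samarium enolate may be protonated or the aldolate may revert before acetylation. The fallback uses known chemistry and no reductant in the ring-closing event; it sets out from 23 and returns at 30. Reductive desulfurization of 23 (SmI2, MeOH, THF, −78 °C) gives the sulfur-free C8–H ketone F1. Kinetic deprotonation at the less substituted C11 (LiN(i-Pr)2, Me3SiCl, THF, −78 °C) gives the kinetic silyl enol ether F2, which IBX·MPO in DMSO dehydrogenates to the cyclohexenone F3. Acidic methanolysis (camphorsulfonic acid, MeOH) gives the allylic alcohol F4 and MnO2 the enone-enal F5. LiN(SiMe3)2 at −78 °C then removes the only kinetically accessible α′-proton (C8–H) to give the lithium α′-enolate F6, which should close ring D through the same chelated aldol transition state to the lithium aldolate F7; acetylation in the flask with Ac2O gives 30.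

2. Step 15. The C6 radical may be trapped by the thiohydroxamate (decarboxylative rearrangement to the C6 pyridyl sulfide) faster than it adds to the enone, and 21 may be lost by hetero-Diels–Alder dimerization. The fallback separates radical addition from sulfur installation; it sets out from 10 and 21 and returns at 23. A non-chain photoredox decarboxylative conjugate addition (Ir[dF(CF3)ppy]2(dtbbpy)PF6, K2HPO4, DMF, blue light) forms the C6–C7 bond on the same convex face and, after protonation of the enolate, gives the sulfur-free ketone F1 described above. Thermodynamic enolization (Me3SiCl, NaI, Et3N, MeCN) then gives the more substituted silyl enol ether F8, and sulfenylation with pyridine-2-sulfenyl chloride (CH2Cl2, −78 °C) gives 23.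

3. Step 5. Facial selectivity in the capture of O2 by the C10 radical may be poor or reversed (oxygen entering syn to the lactone ring). The fallback delivers carbon instead of oxygen to the more accessible face; it sets out from 6 and returns at 8. Addition of the methylcerium reagent (MeMgBr, CeCl3, THF, −78 °C) to the C10 ketone is chemoselective over ester and lactone and non-basic enough to avoid E1cB opening; because it brings in the methyl group where the hydration brings in oxygen, one of the two methods should give the 10R alcohol 8 whichever face is preferred. It makes no new compound.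

**Further compounds**

F1 | step 18 | (4R)-2-{[(1R,3aR,7R,7aS)-3a,7-dimethyl-3-oxo-7-(triethylsilyloxy)octahydro-2-benzofuran-1-yl]methyl}-4-{3-[(tert-butyldimethylsilyl)oxy]prop-1-en-2-yl}cyclohexan-1-one (C2 epimers) | C=C(CO[Si](C)(C)C(C)(C)C)[C@@H]1CCC(=O)C(C[C@H]2OC(=O)[C@]3(C)CCC[C@@](C)(O[Si](CC)(CC)CC)[C@H]23)C1
F2 | step 18 | kinetic trimethylsilyl enol ether of F1 (C9(OSiMe3)=C11) | C=C(CO[Si](C)(C)C(C)(C)C)[C@@H]1CC=C(O[Si](C)(C)C)C(C[C@H]2OC(=O)[C@]3(C)CCC[C@@](C)(O[Si](CC)(CC)CC)[C@H]23)C1
F3 | step 18 | (4S)-6-{[(1R,3aR,7R,7aS)-3a,7-dimethyl-3-oxo-7-(triethylsilyloxy)octahydro-2-benzofuran-1-yl]methyl}-4-{3-[(tert-butyldimethylsilyl)oxy]prop-1-en-2-yl}cyclohex-2-en-1-one (C6 epimers) | C=C(CO[Si](C)(C)C(C)(C)C)[C@@H]1C=CC(=O)C(C[C@H]2OC(=O)[C@]3(C)CCC[C@@](C)(O[Si](CC)(CC)CC)[C@H]23)C1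
F4 | step 18 | allylic alcohol from F3 (4-(3-hydroxyprop-1-en-2-yl)cyclohex-2-en-1-one) | C=C(CO)[C@@H]1C=CC(=O)C(C[C@H]2OC(=O)[C@]3(C)CCC[C@@](C)(O[Si](CC)(CC)CC)[C@H]23)C1
F5 | step 18 | enone-enal from F4 (2-(4-oxocyclohex-2-en-1-yl)prop-2-enal bearing the lactone arm at the α′-carbon) | C=C(C=O)[C@@H]1C=CC(=O)C(C[C@H]2OC(=O)[C@]3(C)CCC[C@@](C)(O[Si](CC)(CC)CC)[C@H]23)C1
F6 | step 18 | lithium α′-enolate of F5 (C8=C9–OLi) | C=C(C=O)[C@@H]1C=CC(O[Li])=C(C[C@H]2OC(=O)[C@]3(C)CCC[C@@](C)(O[Si](CC)(CC)CC)[C@H]23)C1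
F7 | step 18 | lithium C15 alkoxide of the bicyclo[3.2.1]octenone (lithium aldolate; 8R,13S,15R) | C=C1[C@@H]2C=CC(=O)[C@@](C[C@H]3OC(=O)[C@]4(C)CCC[C@@](C)(O[Si](CC)(CC)CC)[C@H]34)(C2)[C@@H]1O[Li]
F8 | step 15 | thermodynamic trimethylsilyl enol ether of F1 (C8=C9(OSiMe3)) | C=C(CO[Si](C)(C)C(C)(C)C)[C@@H]1CCC(O[Si](C)(C)C)=C(C[C@H]2OC(=O)[C@]3(C)CCC[C@@](C)(O[Si](CC)(CC)CC)[C@H]23)C1
F0 | step 5 | none | none
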